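Start from a ratio: the target in the delta run falls from 50.8 % at 180 min to 22.9 % at 1500 min, and the same ratio can be read in the epsilon run. The question is how fast that decline grows with temperature.

the same everywhere: starting material 20 mM; gas 2.7 mM (held)
- delta: second substrate 0.67 equiv; temperature 5 °C; run made earlier
- epsilon: second substrate 1.5 equiv; temperature 40 °C; run made earlier
- Monday's: second substrate 1.00 equiv; temperature 70 °C; time 50 min
- Tuesday's: second substrate 1.00 equiv; temperature 10 °C; time 50 min
- Wednesday's: second substrate 1.00 equiv; temperature 40 °C; time 50 min

| run | time / min | target / % |
|---|---|---|
| delta | 180 | 50.8 |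
| delta | 480 | 40.3 |
| delta | 900 | 28.0 |
| delta | 1500 | 22.9 |
| epsilon | 20.0 | 10.8 |
| epsilon | 50.0 | 12.5 |
| epsilon | 120 | 9.3 |
| epsilon | 240 | 4.2 |

(standard deviation of a reading: 1 percentage point)

- in percentages every species weighs as the starting material in it: one side product counts as two
- at the start none of coupling partner is dissolved
- the numbers in the tables scatter with a standard deviation of 1 percentage point
- steps under discussion: starting material + coupling partner <-> target; second substrate + coupling partner <-> second product; coupling partner <-> dormant form; gas <-> coupling partner; starting material + target -> side product

1. which flask leads in amount of target, in percent of the starting material charged ("all alike" within 1.5 percentage points) (Monday's / Tuesday's / Wednesday's / all alike)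
2. how much target is there at the end, in percent of the starting material charged: Monday's
3. how much target is there at the end, in percent of the starting material charged: Tuesday's
4. how much target is there at the end, in percent of the starting material charged: Wednesday's

Build the flask step by step. With starting material + coupling partner <-> target alone, the target climbs to a plateau and stays there. Add starting material + target -> side product and the target declines, as both runs show. Define the tail constant k as the logarithm of a reading ratio over the time between: 6.04 × 10⁻⁴ min⁻¹ in the delta run, 0.00662 min⁻¹ in the epsilon run. These are readings, with their scatter. Their ratio is 11.0, so define the doubling interval D, the temperature rise that doubles k: 10.1 K.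

Now add the rest: the second substrate and the dormant form draw on the coupling partner, and the gas replaces it. Freeze their joint effect by assuming, as my own reckoning, that past the peak the target level times k is equal between flasks. Take the epsilon peak as Wednesday's estimate, 12.5 %. Monday's k is larger by 7.79, which puts k times the time at 2.58, above one, so Monday's is past its peak at about 1.60 %. Tuesday's lies nearer the delta run at 5 °C, whose first reading at 180 min comes later than Tuesday's 50 min, so the readings do not show on which side of its peak Tuesday's stands, and I do not use the rule there. Bracket it instead: a straight line to the first delta reading gives 14.1 %, and the delta tail run back to the start gives 56.6 %. Tuesday's should lead, narrowly even at the floor.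

The forecast also names Tuesday's, with 3 % for Monday's, 25 % for Tuesday's and 15 % for Wednesday's, on the ground that “Warming therefore speeds every step but disfavours the target”.

The flasks give 1.44 % for Monday's, 36.0 % for Tuesday's and 11.3 % for Wednesday's, so Tuesday's leads, 11 percentage points above the forecast and inside my bracket. In Monday's, making over using stands at 0.996 at 22.3 min. Dividing Wednesday's result by the factor from D gives 1.45 % for Monday's.

    starting material + coupling partner ⇌ target (K = 170 L mol⁻¹, k = 120 L mol⁻¹ min⁻¹, Ea = 49.0 kJ mol⁻¹, ΔH = −28.0 kJ mol⁻¹)
    second substrate + coupling partner ⇌ second product (K = 240 L mol⁻¹, k = 82.0 L mol⁻¹ min⁻¹, Ea = 46.0 kJ mol⁻¹, ΔH = −39.0 kJ mol⁻¹)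
    coupling partner ⇌ dormant form (K = 220, k = 0.0510 min⁻¹, Ea = 96.0 kJ mol⁻¹, ΔH = −73.0 kJ mol⁻¹)
    gas ⇌ coupling partner, rate k4*(csat - [coupling partner]) (kL = 0.250 min⁻¹)
    starting material + target → side product (k = 4.40 L mol⁻¹ min⁻¹, Ea = 71.0 kJ mol⁻¹)
    (constants at 40 °C)

Repeat Monday's at 45 °C: D, applied to Wednesday's result, gives 8.01 %. That flask gives 7.80 %.

(All runs are calculated with constants of no real substance, noise included.)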